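**Retrosynthetic overview**
- The route rests on C2 of the furan ring, the one atom that carries both O1 and the CH2CO2Me chain. Cutting O1–C2 and the CH2–CO2Me bond together leads back to a phenol with an ethynyl methyl carbinol on the future C3a, plus CO and methanol. The alkyne carbons become C2 and the acetate CH2, and the carbinol carbon becomes C3 with its methyl group.
- The carbinol comes from an ortho-hydroxyaryl methyl ketone and ethynylmagnesium bromide. The ketone comes from a 3-aryl-2,5-dimethoxyphenol by ortho-formylation, methyl Grignard addition and oxidation.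
- That phenol comes from 2-hydroxy-5-methoxybenzaldehyde. Bromination, O-methylation and Suzuki coupling place the aryl group at the future C6, and Baeyer–Villiger oxidation turns the formyl-bearing carbon into the phenol that becomes O1.
- Ring order: the benzene ring is bought and the furan ring is closed by carbonylative 5-exo-dig oxypalladation. Reductive removal of the C3 hydroxyl then aromatizes the furan, and hydrogenolysis frees the 4'-phenol.

Key step: step 9

Remark: the target has no stereocentre; the carbinol intermediates of the route are racemates and their stereocentres are destroyed before the end.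

**Route**

Step 1
Reactants: 1 2-hydroxy-5-methoxybenzaldehyde
Product: 2 3-bromo-2-hydroxy-5-methoxybenzaldehyde
Conditions: Br2, NaOAc, AcOH, rt
Reagents that add atoms: bromine, BrBr
Why: Electrophilic aromatic bromination, in which the phenol hydroxyl directs bromine to its only free ortho carbon (the para carbon carries the methoxy group) while NaOAc buffers the HBr.

Step 2
Reactants: 2 3-bromo-2-hydroxy-5-methoxybenzaldehyde
Product: 3 3-bromo-2,5-dimethoxybenzaldehyde
Conditions: MeI, K2CO3, DMF, rt
Reagents that add atoms: iodomethane, CI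
Why: Williamson-type O-methylation (SN2) of the potassium phenoxide, which installs the future C7 methoxy group and removes the acidic phenol before the cross-coupling.

Step 3
Reactants: 3 3-bromo-2,5-dimethoxybenzaldehyde; 4 [4-(benzyloxy)phenyl]boronic acid
Product: 5 3-[4-(benzyloxy)phenyl]-2,5-dimethoxybenzaldehyde
Conditions: Pd(PPh3)4 (3 mol %), K2CO3, 1,4-dioxane/H2O, 90 °C
Reagents that add atoms: none
Why: Suzuki–Miyaura cross-coupling of an aryl bromide with a single ortho substituent and an electron-rich arylboronic acid, under conditions that leave the aldehyde and the benzyl ether untouched.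

Step 4
Reactants: 5 3-[4-(benzyloxy)phenyl]-2,5-dimethoxybenzaldehyde
Product: 7 3-[4-(benzyloxy)phenyl]-2,5-dimethoxyphenol, via aryl formate 6 (not isolated)
Conditions: mCPBA, CH2Cl2, 0 °C to rt; then K2CO3, MeOH, rt
Reagents that add atoms: 3-chloroperbenzoic acid (mCPBA), OOC(=O)c1cccc(Cl)c1
Why: Baeyer–Villiger oxidation of an electron-rich ortho-alkoxybenzaldehyde, in which the aryl group migrates in preference to hydride to give the formate, which mild methanolysis then cleaves to the phenol.

Step 5
Reactants: 7 3-[4-(benzyloxy)phenyl]-2,5-dimethoxyphenol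
Product: 9 4-[4-(benzyloxy)phenyl]-2-hydroxy-3,6-dimethoxybenzaldehyde, via hydroxymethylphenol 8 (not isolated)
Conditions: MgCl2, Et3N, (CH2O)n, MeCN, reflux; aq. HCl work-up
Reagents that add atoms: paraformaldehyde (as formaldehyde), C=O
Why: Magnesium-mediated ortho-formylation of a phenol (Casnati–Skattebøl reaction), in which the magnesium phenoxide delivers formaldehyde to the single free ortho carbon and a second formaldehyde oxidizes the benzylic alkoxide by hydride transfer, so the para carbon is not touched.

Step 6
Reactants: 9 4-[4-(benzyloxy)phenyl]-2-hydroxy-3,6-dimethoxybenzaldehyde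
Product: 10 racemic 5-[4-(benzyloxy)phenyl]-2-(1-hydroxyethyl)-3,6-dimethoxyphenol
Conditions: MeMgBr (3 equiv), THF, 0 °C to rt; aq. NH4Cl
Reagents that add atoms: methylmagnesium bromide, C[Mg]Br
Why: Grignard 1,2-addition to the aldehyde after the first equivalent has deprotonated the phenol; the new carbinol stereocentre forms without control (racemate) and is erased in step 7.

Step 7
Reactants: 10 racemic 5-[4-(benzyloxy)phenyl]-2-(1-hydroxyethyl)-3,6-dimethoxyphenol
Product: 11 1-{4-[4-(benzyloxy)phenyl]-2-hydroxy-3,6-dimethoxyphenyl}ethanone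
Conditions: MnO2 (excess), CH2Cl2, rt
Reagents that add atoms: none
Why: Selective MnO2 oxidation of a benzylic secondary alcohol to the aryl ketone, which leaves the phenol, the methyl ethers and the benzyl ether unchanged.

Step 8
Reactants: 11 1-{4-[4-(benzyloxy)phenyl]-2-hydroxy-3,6-dimethoxyphenyl}ethanone; 12 ethynylmagnesium bromide
Product: 13 racemic 5-[4-(benzyloxy)phenyl]-2-(2-hydroxybut-3-yn-2-yl)-3,6-dimethoxyphenol
Conditions: HC≡CMgBr (4 equiv), THF, 0 °C to rt; aq. NH4Cl
Reagents that add atoms: none
Why: Grignard addition of the acetylide to the ketone, which the neighbouring magnesium phenoxide activates by chelation while excess reagent covers the phenol proton; the new tertiary carbinol stereocentre is racemic and is destroyed in step 10.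

Step 9
Reactants: 13 racemic 5-[4-(benzyloxy)phenyl]-2-(2-hydroxybut-3-yn-2-yl)-3,6-dimethoxyphenol; 14 carbon monoxide; 15 methanol
Product: 16 racemic methyl (E)-2-{6-[4-(benzyloxy)phenyl]-3-hydroxy-4,7-dimethoxy-3-methylbenzofuran-2(3H)-ylidene}acetate
Conditions: PdI2 (2 mol %), KI (20 mol %), CO/air (4:1, 40 atm), MeOH, 50 °C
Reagents that add atoms: none
Why: PdI2, held in solution as K2PdI4, coordinates the terminal alkyne of 13 and the phenol oxygen attacks the internal alkyne carbon anti to the metal, closing the furan ring in the 5-exo-dig mode (O1–C2) and leaving a vinylpalladium iodide on the former terminal carbon. CO inserts into that C–Pd bond with retention and methanol cleaves the acylpalladium to the ester (new CH–CO2Me bond), releasing zerovalent palladium and HI, which the oxygen of the air returns to PdI2 by way of I2. The closest known reaction type is the PdI2/KI-catalysed oxidative heterocyclization–alkoxycarbonylation of terminal alkynes that carry a tethered hydroxyl or phenol nucleophile, which gives E-configured 2-(alkoxycarbonylmethylene) oxygen heterocycles. No stereocentre is created, since the racemic carbinol carbon of 13 becomes C3 unchanged; the E geometry of the exocyclic alkene follows from anti oxypalladation and retentive CO insertion. The step needs 5-exo closure by the phenol to win over 6-endo attack, over dicarbonylation of the alkyne to a maleate and over ionization of the C3 carbinol; the one-carbon link between arene and alkyne, the higher nucleophilicity of the phenol compared with the tertiary alcohol (which could only close a four-membered ring) and the low standing concentration of HI under aerobic reoxidation at moderate temperature should secure this.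

Step 10
Reactants: 16 racemic methyl (E)-2-{6-[4-(benzyloxy)phenyl]-3-hydroxy-4,7-dimethoxy-3-methylbenzofuran-2(3H)-ylidene}acetate
Product: 17 methyl 2-{6-[4-(benzyloxy)phenyl]-4,7-dimethoxy-3-methylbenzofuran-2-yl}acetate
Conditions: Et3SiH (3 equiv), TFA (10 equiv), CH2Cl2, 0 °C
Reagents that add atoms: none
Why: Ionic deoxygenation (ionic hydrogenation): TFA ionizes the tertiary benzylic, allylic alcohol to a cation delocalized over C3 and the exocyclic carbon and stabilized by O1 and the ring methoxy groups, and hydride transfer from Et3SiH to either terminus, followed if needed by acid-mediated tautomerization, should give the aromatic benzofuran-2-acetate.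

Step 11
Reactants: 17 methyl 2-{6-[4-(benzyloxy)phenyl]-4,7-dimethoxy-3-methylbenzofuran-2-yl}acetate
Product: 18 Phenylcandilide B, methyl 2-[6-(4-hydroxyphenyl)-4,7-dimethoxy-3-methylbenzofuran-2-yl]acetate
Conditions: H2 (1 atm), 10% Pd/C, EtOAc/MeOH, rt
Reagents that add atoms: none
Why: Catalytic hydrogenolysis of the benzyl aryl ether over Pd/C, under which the tetrasubstituted benzofuran C2=C3 bond, the methyl ethers and the ester are not reduced.

**Compound list**
1 | 2-hydroxy-5-methoxybenzaldehyde | COc1ccc(O)c(C=O)c1 | starting material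
2 | 3-bromo-2-hydroxy-5-methoxybenzaldehyde | COc1cc(Br)c(O)c(C=O)c1 | intermediate
3 | 3-bromo-2,5-dimethoxybenzaldehyde | COc1cc(Br)c(OC)c(C=O)c1 | intermediate
4 | [4-(benzyloxy)phenyl]boronic acid | OB(O)c1ccc(OCc2ccccc2)cc1 | starting material
5 | 3-[4-(benzyloxy)phenyl]-2,5-dimethoxybenzaldehyde | COc1cc(C=O)c(OC)c(-c2ccc(OCc3ccccc3)cc2)c1 | intermediate
6 | 3-[4-(benzyloxy)phenyl]-2,5-dimethoxyphenyl formate (not isolated) | COc1cc(OC=O)c(OC)c(-c2ccc(OCc3ccccc3)cc2)c1 | intermediate
7 | 3-[4-(benzyloxy)phenyl]-2,5-dimethoxyphenol | COc1cc(O)c(OC)c(-c2ccc(OCc3ccccc3)cc2)c1 | intermediate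
8 | 5-[4-(benzyloxy)phenyl]-2-(hydroxymethyl)-3,6-dimethoxyphenol (as its magnesium salt, not isolated) | COc1cc(-c2ccc(OCc3ccccc3)cc2)c(OC)c(O)c1CO | intermediate
9 | 4-[4-(benzyloxy)phenyl]-2-hydroxy-3,6-dimethoxybenzaldehyde | COc1cc(-c2ccc(OCc3ccccc3)cc2)c(OC)c(O)c1C=O | intermediate
10 | racemic 5-[4-(benzyloxy)phenyl]-2-(1-hydroxyethyl)-3,6-dimethoxyphenol | COc1cc(-c2ccc(OCc3ccccc3)cc2)c(OC)c(O)c1C(C)O | intermediate
11 | 1-{4-[4-(benzyloxy)phenyl]-2-hydroxy-3,6-dimethoxyphenyl}ethanone | COc1cc(-c2ccc(OCc3ccccc3)cc2)c(OC)c(O)c1C(C)=O | intermediate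
12 | ethynylmagnesium bromide | C#C[Mg]Br | starting material
13 | racemic 5-[4-(benzyloxy)phenyl]-2-(2-hydroxybut-3-yn-2-yl)-3,6-dimethoxyphenol | C#CC(C)(O)c1c(OC)cc(-c2ccc(OCc3ccccc3)cc2)c(OC)c1O | intermediate
14 | carbon monoxide | [C-]#[O+] | starting material
15 | methanol | CO | starting material
16 | racemic methyl (E)-2-{6-[4-(benzyloxy)phenyl]-3-hydroxy-4,7-dimethoxy-3-methylbenzofuran-2(3H)-ylidene}acetate | COC(=O)/C=C1/Oc2c(OC)c(-c3ccc(OCc4ccccc4)cc3)cc(OC)c2C1(C)O | intermediate
17 | methyl 2-{6-[4-(benzyloxy)phenyl]-4,7-dimethoxy-3-methylbenzofuran-2-yl}acetate | COC(=O)Cc1oc2c(OC)c(-c3ccc(OCc4ccccc4)cc3)cc(OC)c2c1C | intermediate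
18 | Phenylcandilide B, methyl 2-[6-(4-hydroxyphenyl)-4,7-dimethoxy-3-methylbenzofuran-2-yl]acetate | COC(=O)Cc1oc2c(OC)c(-c3ccc(O)cc3)cc(OC)c2c1C | target

**Step count**
Total step count: 11. Longest linear sequence: 11 steps (1 to 18).

**Steps most likely to fail**

1. Step 9. The vinylpalladium intermediate may be diverted into a second carbonylation of the alkyne or arise from 6-endo closure. The electron-rich phenol ring may be iodinated or oxidized by the I2/air couple. HI may ionize the tertiary carbinol before or after ring closure, so that methanol substitution, elimination or Meyer–Schuster-type rearrangement erode the mass balance. Material that has only exchanged or lost the C3 hydroxyl would be expected to converge on 17 in step 10.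
Fallback: it sets out from 11 and comes back at 17, bypassing steps 8 to 10 with classical chemistry. O-Alkylation of 11 with methyl bromoacetate (K2CO3, DMF, 90 °C) should give methyl 2-{2-acetyl-5-[4-(benzyloxy)phenyl]-3,6-dimethoxyphenoxy}acetate F1. Under the same conditions this should close by intramolecular aldol condensation (Rap–Stoermer-type) to methyl 6-[4-(benzyloxy)phenyl]-4,7-dimethoxy-3-methylbenzofuran-2-carboxylate F2. Saponification (LiOH, THF/H2O) should give 6-[4-(benzyloxy)phenyl]-4,7-dimethoxy-3-methylbenzofuran-2-carboxylic acid F3. Oxalyl chloride with catalytic DMF should give 6-[4-(benzyloxy)phenyl]-4,7-dimethoxy-3-methylbenzofuran-2-carbonyl chloride F4. Trimethylsilyldiazomethane should give 1-{6-[4-(benzyloxy)phenyl]-4,7-dimethoxy-3-methylbenzofuran-2-yl}-2-diazoethanone F5. Wolff rearrangement (silver benzoate PhCO2Ag, Et3N, MeOH) should then deliver 17 (Arndt–Eistert homologation).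

2. Step 8. The Grignard reagent may enolize the di-ortho-substituted, chelated ketone instead of adding, returning 11 after work-up, or addition may stall at partial conversion.
Fallback: it sets out from 11 and comes back at 13. Silylation (TBSOTf, 2,6-lutidine, CH2Cl2) should give 1-{4-[4-(benzyloxy)phenyl]-2-[(tert-butyldimethylsilyl)oxy]-3,6-dimethoxyphenyl}ethanone F6. Addition of the weakly basic organocerium reagent made from lithium (trimethylsilyl)acetylide (LiC≡CSiMe3) and CeCl3 in THF at −78 °C should give racemic 2-{4-[4-(benzyloxy)phenyl]-2-[(tert-butyldimethylsilyl)oxy]-3,6-dimethoxyphenyl}-4-(trimethylsilyl)but-3-yn-2-ol F7. Tetrabutylammonium fluoride (THF, 0 °C) should remove both silyl groups to give 13.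

3. Step 10. The delocalized cation may alkylate the electron-rich rings of a second molecule (Friedel–Crafts dimerization) faster than it is reduced. The benzofuran C2=C3 bond may be over-reduced by ionic hydrogenation. The benzyl ether may be lost early in acid.
Fallback: it sets out from 16 and comes back at 18. Hydrogenation over Pd/C (H2, EtOAc, rt) should saturate the exocyclic enol-ether double bond and cleave the benzyl ether, giving methyl 2-[3-hydroxy-6-(4-hydroxyphenyl)-4,7-dimethoxy-3-methyl-2,3-dihydrobenzofuran-2-yl]acetate F8 as a mixture of racemic diastereomers. Catalytic TsOH in toluene at 60 °C should then eliminate water across C2–C3 through the tertiary benzylic cation (E1) and give the aromatic benzofuran 18 directly, so that step 11 is not needed.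

**Further compounds**
F1 | step 9 | methyl 2-{2-acetyl-5-[4-(benzyloxy)phenyl]-3,6-dimethoxyphenoxy}acetate | COC(=O)COc1c(OC)c(-c2ccc(OCc3ccccc3)cc2)cc(OC)c1C(C)=O
F2 | step 9 | methyl 6-[4-(benzyloxy)phenyl]-4,7-dimethoxy-3-methylbenzofuran-2-carboxylate | COC(=O)c1oc2c(OC)c(-c3ccc(OCc4ccccc4)cc3)cc(OC)c2c1C
F3 | step 9 | 6-[4-(benzyloxy)phenyl]-4,7-dimethoxy-3-methylbenzofuran-2-carboxylic acid | OC(=O)c1oc2c(OC)c(-c3ccc(OCc4ccccc4)cc3)cc(OC)c2c1C
F4 | step 9 | 6-[4-(benzyloxy)phenyl]-4,7-dimethoxy-3-methylbenzofuran-2-carbonyl chloride | ClC(=O)c1oc2c(OC)c(-c3ccc(OCc4ccccc4)cc3)cc(OC)c2c1C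
F5 | step 9 | 1-{6-[4-(benzyloxy)phenyl]-4,7-dimethoxy-3-methylbenzofuran-2-yl}-2-diazoethanone | [N-]=[N+]=CC(=O)c1oc2c(OC)c(-c3ccc(OCc4ccccc4)cc3)cc(OC)c2c1C
F6 | step 8 | 1-{4-[4-(benzyloxy)phenyl]-2-[(tert-butyldimethylsilyl)oxy]-3,6-dimethoxyphenyl}ethanone | COc1cc(-c2ccc(OCc3ccccc3)cc2)c(OC)c(O[Si](C)(C)C(C)(C)C)c1C(C)=O
F7 | step 8 | racemic 2-{4-[4-(benzyloxy)phenyl]-2-[(tert-butyldimethylsilyl)oxy]-3,6-dimethoxyphenyl}-4-(trimethylsilyl)but-3-yn-2-ol | COc1cc(-c2ccc(OCc3ccccc3)cc2)c(OC)c(O[Si](C)(C)C(C)(C)C)c1C(C)(O)C#C[Si](C)(C)C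
F8 | step 10 | methyl 2-[3-hydroxy-6-(4-hydroxyphenyl)-4,7-dimethoxy-3-methyl-2,3-dihydrobenzofuran-2-yl]acetate (racemic diastereomers) | COC(=O)CC1Oc2c(OC)c(-c3ccc(O)cc3)cc(OC)c2C1(C)O
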